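**Remarks on the chemistry (made before the route)**

- Locants: the carbocycle is C1 (CH–O‑tiglate), C2, C3 (CMe=), C4 (=CH), C5 (CH–OAc), C6, C7 (CMe–OH), C8 (=CH), C9 (lactone O–C=), C10 (butenolide β‑carbon); C11 is the butenolide α‑carbon, C12 the lactone carbonyl, C13 the acetoxymethyl carbon. The same locants are used for every intermediate. Ring A is C1–C2–C3–C4–C9–C10, ring B is C4–C5–C6–C7–C8–C9.
- Check of the structures: the descriptors at C1, C5 and C7 of the bicyclic epoxy ketone and of the cyclodecynone were compared with the target atom by atom. The spatial arrangement is the same in all three, so no configuration has to be corrected. Only the CIP labels change with the neighbours: 1S,5R,7S in the epoxy ketone, 1R,5R,7S in the ynone and in the target.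
- What was changed is the protection and the way to the bicycle. C5–O and C7–O are tied as one cyclic carbonate. C5 is set by a catalyst and not in a ring closure. The enone is epoxidised under neutral conditions. After the fragmentation C9 is masked as an enol silane, not as a ketal.
- Assumption 1: the lipase acetylates the (S)‑alcohol faster, so that (R)‑4 is the recovered alcohol; if the sense is the opposite, the acetate is taken and cleaved with the same enzyme in buffer.
- Assumption 2: the epoxide of 16 is drawn anti to the carbonate bridge (the expected face); the other face would fragment to the same ynone.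

## Structural features

The target is a ten‑membered carbocycle (C1–C10) fused along C9–C10 to a butenolide whose ring oxygen sits on C9. C9 is also one end of the exocyclic C8=C9 double bond, so the core is a cross‑conjugated γ‑alkylidene butenolide (a dienol lactone), with an acetoxymethyl group (C13) on C11. The ring carries three carbinol centres: C1 (tiglate, allylic to C10=C11), C5 (acetate, allylic to the cis trisubstituted C3=C4 alkene) and C7 (free tertiary alcohol with a methyl group, allylic to C8=C9). C5 and C7 are 1,3‑related; C1 is remote from both. The fragile parts are the enol lactone (base, nucleophiles), the tertiary allylic C7–OH (acid), and the three esters, of which one tiglate must be told apart from two acetates. The real difficulties are the medium ring with two ring‑cis double bonds, the relation of C1 to the C5/C7 pair across that ring, and the choice between the two α‑positions (C8, C10) of the C9 carbonyl when the butenolide is built. The key step uses the fact that C9 (carbonyl level) and the C3=C4 alkene are 1,5‑related: a C9 ketone and a C3≡C4 alkyne are exactly what remains when the C4–C9 bond shared by rings A and B of a ring‑fusion α,β‑epoxy ketone (ketone C3, epoxide C4–C9) is cut. A ring alkyne can then only give the cis alkene on syn addition.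

## Logic of the disconnections

**32 ⇒ 30 + 31.** The C1–O acyl bond is cut last. The tiglate is the ester that differs from the other two, and it would not survive Grignard, enolate or fluoride chemistry. The forward step must acylate a secondary allylic alcohol next to a free tertiary one.

**30 ⇒ 29 ⇒ 28 ⇒ 27.** The C5 acetate and the two free hydroxyls are traced back to a silylene across C5/C7 and a silyl ether at C1. This gives one robust group for the acid‑sensitive allylic and tertiary oxygens while the butenolide is made. The demand is that fluoride removes the silylene before the C1 silyl ether.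

**27 ⇒ 26 ⇒ 23 + 25.** The butenolide is cut at C10–C11 and at the lactone C12–O bond. This returns a C9 carbonyl derivative and a three‑carbon α‑keto ester that already carries the C13 acetate. The ring‑cis C8=C9 geometry is enforced by the ring. The forward aldol must take place at C10 and not at C8, which is secured by using a regiodefined enol silane.

**23 ⇒ 22 ⇒ 20.** The C3–CH3 bond is cut to a ring alkyne. A syn carbometalation directed by the C5 alkoxide must place methyl on C3 and give the cis alkene. It needs a free C5–OH, a silylated C1–O and a masked C9 carbonyl.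

**20 ⇒ 19.** The enol silane goes back to the C9 ketone. The forward step must enolise toward C10 without a free enolate that could expel the β‑oxygens.

**19 ⇒ 16 + 17 (key).** The ten‑membered ynone is reconnected across C4–C9 to a six‑six epoxy ketone. The gain is that the medium ring is never closed by bond formation and that C1, C5 and C7 can be set on a rigid bicycle. The forward fragmentation must be faster than β‑elimination of the C1 silyloxy group.

**16 ⇒ 15.** The epoxide oxygen is removed to give the ring‑fusion enone. The demand is an epoxidation that spares a carbonate and a β‑silyloxy ketone.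

**15 ⇒ 14 ⇒ 13 ⇒ 12.** The C7–O bond and the C7 methyl are traced back to an exocyclic methylene and the C5 hydroxyl. Intramolecular delivery of oxygen from C5 must make the C5/C7 relation cis, and the same operation installs the diol protection.

**12 ⇒ 10.** Ring B is opened at C8–C9 to an allylic chloride and a vinylogous ester carbonyl. No lasting stereocentre is formed in the closure. The nucleophile must attack the carbonyl carbon and not the alkoxy‑bearing carbon, because that choice decides the sense of C1.

**10 ⇒ 7 + 9.** The C5–C6 bond is cut to an aldehyde and a bifunctional allylstannane. C5 is created intermolecularly under catalyst control, independent of the remote C1.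

**7 ⇒ 6 ⇒ 5.** The formyl carbon C5 is removed from C4 by way of the α‑iodide. This uses the enol‑ether character of that carbon.

**5 ⇒ 4 ⇒ 3 ⇒ 2 ⇒ 1.** The silyl ether, the resolution, the enol ether and the partial reduction lead back to the symmetric triphenol. C1 becomes a stereocentre when the dione is desymmetrised as its mono enol ether, and one enantiomer is selected there.

**9 ⇐ 8 and 25 ⇐ 24.** Each reagent comes from a commercial halide by one substitution.

## Other disconnections considered

**Alternative 1:** the cut is at C9–C10 together with the lactone C12–O bond. In the forward step a C10 vinyl iodide bearing a cis ester adds to a C9 aldehyde under CrCl2 with catalytic NiCl2 (Nozaki–Hiyama–Kishi), and the chromium alkoxide lactonises to give A1, the ten‑membered ring fused to a γ‑H butenolide.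
- In its favour: it is convergent. The esters at C1 and C5, the C3=C4 geometry and all three carbinol centres are made on open chains. There is no question of C8 versus C10 enolisation, and on that point it is better than the chosen plan. It also needs fewer protecting‑group steps at the end.
- Against it: the medium ring is closed by bond formation at high dilution with a hindered tetrasubstituted vinyl iodide. C9 comes out at the alcohol level, so the C8=C9 bond must still be introduced by oxidation next to the tertiary C7 centre, in the presence of all the esters.
- Comparison: the chosen plan gets the ring without cyclisation entropy and gets C9 at the right oxidation level directly from the mechanism. It pays with a longer linear sequence and with the regiochemical problem at C9. In step count the two are comparable once the late dehydrogenation of A1 is included.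

**Alternative 2:** the butenolide is carried as a furan and the cut is at C4–C5. A (Z)‑C4 vinyl iodide adds to a C5 aldehyde (CrCl2, catalytic NiCl2) to give A2, a furan‑fused ten‑membered ring with the C5 carbinol.
- In its favour: the furan is robust. The C3=C4 geometry is fixed in the iodide before closure, which is equal in reliability to the syn carbometalation of the chosen plan. C10–C11 is part of the aromatic ring from the start, so again no enolate regiochemistry arises; on that point it is better.
- Against it: C5 is created during the macrocyclisation and its configuration depends on the ring conformation and not on a reagent. The ring closure carries the entropic cost. The furan must later be oxidised regioselectively to the γ‑alkylidene butenolide next to a trisubstituted alkene and a tertiary carbinol.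
- Comparison: the chosen plan fixes C5 with a catalyst before any ring exists and makes the butenolide from a ketone without an oxidation. Alternative 2 could be shorter if the furan oxidation is clean.

**Alternative 3:** the cut is at C5–C6. A lithiated 2‑alkenyl‑1,3‑dithiane (C5) opens a C6–C7 epoxide at its CH2 terminus to give A3, a furan‑fused ring with a C5 dithiane and the free C7 carbinol.
- In its favour: C7 comes from an enantiopure 2,2‑disubstituted epoxide and is not touched in the ring closure. For C7 this is equal to or better than the chosen plan. The new bond is made at an unhindered CH2 beside the quaternary centre.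
- Against it: the alkenyl dithiane anion is ambident (α versus γ attack). The furan C–H can be metalated under the same conditions. The ring is again closed by bond formation. After closure the dithiane must be removed, the C5 ketone reduced with control, and the furan oxidised.
- Comparison: the chosen plan has more steps before the medium ring but fewer after it. It sets C5 and C7 together on a bicycle, while A3 still lacks C5 and the butenolide.

Key step: step 14

## Route

Step 1
Reactants: 1 phloroglucinol
Product: 2 5-hydroxycyclohexane-1,3-dione
Conditions: NaBH4, aq. NaOH, 0 °C → rt; then HCl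
Reagents that add atoms: none
Why: Borohydride reduces one carbonyl of the triketo tautomer of the phenolate and the product is shielded from further reduction as its β-diketonate (partial reduction of a polyphenol keto tautomer, the usual access to dihydrophloroglucinol).

Step 2
Reactants: 2 5-hydroxycyclohexane-1,3-dione
Product: 3 rac-3-ethoxy-5-hydroxycyclohex-2-en-1-one
Conditions: EtOH, TsOH·H2O (cat.), PhMe, 4 Å MS, rt
Reagents that add atoms: ethanol, CCO
Why: Acid-catalysed mono enol etherification of a cyclic 1,3-dione (vinylogous ester formation) desymmetrises the dione, so the C5 carbinol becomes a stereocentre and 3 is racemic; the low temperature limits dehydration toward the phenol.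

Step 3
Reactants: 3 rac-3-ethoxy-5-hydroxycyclohex-2-en-1-one
Product: 4 (R)-3-ethoxy-5-hydroxycyclohex-2-en-1-one (recovered alcohol)
Conditions: vinyl acetate, Candida antarctica lipase B (immobilised), MTBE, 30 °C, run slightly past half conversion
Reagents that add atoms: none
Why: Lipase-catalysed kinetic resolution by enantioselective transesterification; by the empirical size rule the (S)-alcohol (ethoxy-bearing side as the large group) should be acetylated faster, and going past half conversion raises the enantiomeric purity of recovered (R)-4, which becomes C1 of the target.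

Step 4
Reactants: 4 (R)-3-ethoxy-5-hydroxycyclohex-2-en-1-one
Product: 5 (R)-5-(tert-butyldimethylsilyloxy)-3-ethoxycyclohex-2-en-1-one
Conditions: TBSCl, imidazole, DMF, rt
Reagents that add atoms: tert-butyldimethylsilyl chloride, CC(C)(C)[Si](C)(C)Cl
Why: Standard silylation of a secondary alcohol under non-acidic conditions, which also avoids the acid-catalysed alkoxy transposition that would racemise the vinylogous ester.

Step 5
Reactants: 5 (R)-5-(tert-butyldimethylsilyloxy)-3-ethoxycyclohex-2-en-1-one
Product: 6 (R)-5-(tert-butyldimethylsilyloxy)-3-ethoxy-2-iodocyclohex-2-en-1-one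
Conditions: N-iodosuccinimide, MeCN, 0 °C → rt
Reagents that add atoms: N-iodosuccinimide, O=C1CCC(=O)N1I
Why: The α-carbon of a β-alkoxy enone is an enol-ether carbon and is iodinated by the electrophilic iodine source (α-halogenation of a vinylogous ester); this carbon is the future C4.

Step 6
Reactants: 6 (R)-5-(tert-butyldimethylsilyloxy)-3-ethoxy-2-iodocyclohex-2-en-1-one
Product: 7 (R)-4-(tert-butyldimethylsilyloxy)-2-ethoxy-6-oxocyclohex-1-ene-1-carbaldehyde
Conditions: CO (3 atm), Bu3SnH (slow addition), Pd(PPh3)4 (cat.), PhMe, 50 °C
Reagents that add atoms: carbon monoxide, [C-]#[O+]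
Why: Palladium-catalysed reductive carbonylation (formylation) of a vinyl iodide: oxidative addition, CO insertion and hydride transfer from the tin hydride install C5 as the aldehyde under anhydrous neutral conditions that spare the hydrolytically labile alkoxymethylene dicarbonyl unit.

Step 7
Reactants: 8 3-chloro-2-(chloromethyl)prop-1-ene
Product: 9 tributyl[2-(chloromethyl)prop-2-en-1-yl]stannane
Conditions: Bu3SnH, LDA, THF, 0 °C; then 8 (excess), −78 °C
Reagents that add atoms: tributyltin hydride, CCCC[SnH](CCCC)CCCC
Why: SN2 (or degenerate SN2′) displacement of one allylic chloride by the stannyl anion; the excess of dichloride suppresses the second substitution and gives the bifunctional allylstannane that supplies C6, C7 and C8.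

Step 8
Reactants: 7 (R)-4-(tert-butyldimethylsilyloxy)-2-ethoxy-6-oxocyclohex-1-ene-1-carbaldehyde; 9 tributyl[2-(chloromethyl)prop-2-en-1-yl]stannane
Product: 10 (R)-5-(tert-butyldimethylsilyloxy)-2-[(1R)-3-(chloromethyl)-1-hydroxybut-3-en-1-yl]-3-ethoxycyclohex-2-en-1-one
Conditions: (R)-BINOL, Ti(OiPr)4 (cat.), 4 Å MS, CH2Cl2, −20 °C
Reagents that add atoms: none
Why: Keck asymmetric allylation (BINOL–titanium Lewis acid, allylstannane, open transition state) forms C5–C6 under catalyst control, so C5 is set independently of the remote C1; the (R)-ligand should give the (R)-carbinol, the usual sense for aldehydes whose substituent outranks the allyl group, and the allylic chloride is not touched.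

Step 9
Reactants: 10 (R)-5-(tert-butyldimethylsilyloxy)-2-[(1R)-3-(chloromethyl)-1-hydroxybut-3-en-1-yl]-3-ethoxycyclohex-2-en-1-one
Product: 12 ring-fusion enone (1S,5R)-1-(tert-butyldimethylsilyloxy)-5-hydroxy-7-methylidenebicyclo[4.4.0]dec-4(9)-en-3-one (target locants), via tertiary carbinol 11 (not isolated)
Conditions: In powder, NaI, DMF, rt; then 1 M HCl, THF, 0 °C
Reagents that add atoms: water, O
Why: Barbier allylation: the allylindium formed from the allylic chloride tolerates the free hydroxyl and adds 1,2 to the C9 carbonyl in a six-membered ring closure (6-exo-trig), and acid then ionises the tertiary allylic carbinol and hydrolyses the enol ether (Stork–Danheiser transposition) to the ring-fusion enone; no lasting stereocentre is formed and, because the nucleophile attacks only the carbonyl carbon, C1 keeps its sense.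

Step 10
Reactants: 12 ring-fusion enone with free C5 hydroxyl
Product: 13 (1S,5R)-5-(tert-butoxycarbonyloxy) derivative of 12
Conditions: Boc2O, DMAP (cat.), MeCN, rt
Reagents that add atoms: di-tert-butyl dicarbonate, CC(C)(C)OC(=O)OC(=O)OC(C)(C)C
Why: DMAP-catalysed acylation of the secondary allylic alcohol gives the tert-butyl carbonate that will deliver oxygen to C7 from the C5 face.

Step 11
Reactants: 13 C5 tert-butyl carbonate
Product: 14 (1S,5R,7R)-7-(iodomethyl) 5,7-cyclic carbonate of the ring-fusion enone
Conditions: IBr, PhMe, −80 °C
Reagents that add atoms: iodine monobromide, IBr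
Why: Iodocarbonate cyclisation: the iodonium ion of the electron-rich exocyclic alkene (the enone alkene is inert) is opened at the tertiary carbon C7 by the carbonate carbonyl oxygen with loss of the tert-butyl group; that oxygen can reach C7 only from the face of C5–O, so the C7–O bond is formed cis to C5–O.

Step 12
Reactants: 14 iodomethyl cyclic carbonate
Product: 15 (1S,5R,7R)-1-(tert-butyldimethylsilyloxy)-7-methyl-5,7-(carbonyldioxy)bicyclo[4.4.0]dec-4(9)-en-3-one (target locants)
Conditions: Bu3SnH, AIBN (cat.), PhH, 80 °C
Reagents that add atoms: none
Why: Radical chain reduction of the primary iodide turns CH2I into the C7 methyl group; hydrogen transfer from the stannane outruns any transannular addition to the enone.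

Step 13
Reactants: 15 methyl cyclic carbonate enone
Product: 16 (1S,5R,7S)-4,9-epoxide of 15 (epoxide anti to the carbonate bridge), the α,β-epoxy ketone
Conditions: dimethyldioxirane, acetone, 0 °C → rt
Reagents that add atoms: dimethyldioxirane, CC1(C)OO1
Why: Dimethyldioxirane epoxidises alkyl-rich enone double bonds under neutral conditions, so neither the base-labile carbonate nor the β-silyloxy ketone meets the alkaline peroxide normally used; attack anti to the carbonate bridge is expected and the face is without consequence for the next step.

Step 14
Reactants: 16 α,β-epoxy ketone; 17 p-toluenesulfonyl hydrazide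
Product: 19 (1R,5R,7S)-1-(tert-butyldimethylsilyloxy)-7-methyl-5,7-(carbonyldioxy)cyclodec-3-yn-9-one (target locants), via tosylhydrazone 18 (not isolated)
Conditions: TsNHNH2, AcOH–CH2Cl2 (1:1), −20 °C → rt
Reagents that add atoms: none
Why: Condensation of the C3 ketone with the sulfonyl hydrazide gives tosylhydrazone 18. Loss of the N–H proton opens the epoxide at C4–O and gives a tosylazo alkene (C3=C4) with an alkoxide on C9. A Grob-type collapse then forms C9=O, breaks the C4–C9 bond shared by the two six-membered rings, makes the C3≡C4 triple bond and expels nitrogen and sulfinate. The closest known reaction type is the Eschenmoser–Tanabe fragmentation of ring-fusion epoxy octalones to cyclodec-5-ynones. No ring is closed by bond formation, so no closure mode applies: the ten-membered ring appears because the shared bond is cut, and the carbonate stays as a bridge. No stereocentre is made, and C1, C5 and C7 are not at the reacting carbons. The step needs chemoselectivity against β-elimination of the C1 silyloxy group and against acid opening of the epoxide; this is secured by acetic acid buffering at low temperature, by the fast intramolecular epoxide opening once the hydrazone exists, and by an acid-stable, electron-withdrawing carbonate on C5/C7 in place of acid-labile ethers.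

Step 15
Reactants: 19 cyclodecynone
Product: 20 C9 tert-butyldimethylsilyl enol ether (C9=C10) of 19
Conditions: TBSOTf, Et3N, CH2Cl2, −78 → 0 °C
Reagents that add atoms: tert-butyldimethylsilyl triflate, CC(C)(C)[Si](C)(C)OS(=O)(=O)C(F)(F)F
Why: Soft enolisation (silyl triflate and amine) gives the enol silane without a free enolate, so neither the C1 silyloxy group nor the C7 carbonate oxygen can be expelled; the proton should be lost from C10 because C8 is neopentyl-like beside the fully substituted C7, and the enol silane both masks C9 toward the Grignard reagent (a medium-ring ketone resists ketalisation) and serves as the nucleophile of step 19.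

Step 16
Reactants: 20 enol silane with C5/C7 carbonate
Product: 22 (1R,3Z,5R,7S)-diol with C3 methyl and cis C3=C4 alkene, via alkynediol 21 (not isolated)
Conditions: MeMgBr (8 equiv), THF, 0 °C → rt; then Fe(acac)3 (cat.), 0 °C; aq. NH4Cl
Reagents that add atoms: methylmagnesium bromide, C[Mg]Br
Why: The Grignard reagent first cleaves the cyclic carbonate to the C5/C7 magnesium alkoxides (21); with the iron catalyst the C5 alkoxide then directs a syn carbomagnesiation, methyl to the distal C3 and magnesium to C4 in a five-membered chelate, so protonation gives the ring-cis (3Z) alkene; the C1 oxygen is silylated and cannot direct the opposite regiochemistry.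

Step 17
Reactants: 22 (3Z)-diol
Product: 23 C5/C7 di-tert-butylsilylene derivative of 22
Conditions: tBu2Si(OTf)2, 2,6-lutidine, CH2Cl2, 0 °C
Reagents that add atoms: di-tert-butylsilyl bis(trifluoromethanesulfonate), CC(C)(C)[Si](OS(=O)(=O)C(F)(F)F)(OS(=O)(=O)C(F)(F)F)C(C)(C)C
Why: Silylene formation on the cis-1,3-diol protects the allylic C5 and the tertiary C7 oxygen in one group that tolerates Lewis and protic acid and is removed by fluoride.

Step 18
Reactants: 24 ethyl bromopyruvate
Product: 25 ethyl 3-acetoxy-2-oxopropanoate
Conditions: KOAc, acetone, rt
Reagents that add atoms: potassium acetate, CC(=O)[O-].[K+]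
Why: SN2 displacement of the α-bromide of a ketone by acetate gives the C11–C13 unit with the C13 acetate already in place.

Step 19
Reactants: 23 silylene-protected enol silane; 25 ethyl 3-acetoxy-2-oxopropanoate
Product: 26 aldol adduct with C9 ketone and C10–C11 bond (C11 tertiary alcohol, ethyl ester, acetoxymethyl; C10 and C11 epimer mixture)
Conditions: BF3·OEt2, CH2Cl2, −78 °C
Reagents that add atoms: none
Why: Mukaiyama aldol addition: the Lewis acid activates the keto group of the α-keto ester and the C10 terminus of the enol silane attacks it, so the C10–C11 bond is fixed regiochemically; both new stereocentres become sp2 in the next step and their configuration does not matter.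

Step 20
Reactants: 26 aldol adduct
Product: 27 (1R,3Z,5R,7S,8E)-dienol lactone with C1 silyl ether and C5/C7 silylene
Conditions: TsOH·H2O (cat.), PhMe, 4 Å MS, 80 °C
Reagents that add atoms: none
Why: Acid-mediated dehydrative enol lactonisation of a γ-keto ester aldol adduct: loss of water gives the C10=C11 alkylidene, whose geometrical isomers interconvert under acid, and the C9 enol is acylated by the ester with loss of ethanol; the ring allows only the ring-cis (8E) alkene, and the silyl-protected allylic and tertiary oxygens resist ionisation better than free or acylated ones.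

Step 21
Reactants: 27 silylene-protected dienol lactone
Product: 28 C5,C7-diol with C1 silyl ether
Conditions: HF·pyridine, pyridine, THF, 0 °C
Reagents that add atoms: none
Why: Buffered fluoride cleaves the cyclic dialkoxysilane much faster than the secondary TBS ether at 0 °C and frees only C5–OH and C7–OH.

Step 22
Reactants: 28 C5,C7-diol
Product: 29 C5 acetate with free C7 tertiary alcohol and C1 silyl ether
Conditions: Ac2O, pyridine, DMAP (cat.), CH2Cl2, 0 °C
Reagents that add atoms: acetic anhydride, CC(=O)OC(C)=O
Why: Acetylation of the secondary allylic C5 alcohol; the tertiary C7 alcohol does not react under these conditions.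

Step 23
Reactants: 29 C5 acetate
Product: 30 C1 alcohol (C5 and C13 acetates, free C7 alcohol)
Conditions: HF·pyridine, THF, rt
Reagents that add atoms: none
Why: Desilylation of the remaining secondary TBS ether with HF·pyridine, conditions that the enol lactone, the allylic acetates and the tertiary allylic alcohol should tolerate.

Step 24
Reactants: 30 C1 alcohol; 31 tiglic acid
Product: 32 CNP0166369.1
Conditions: 2,4,6-trichlorobenzoyl chloride, Et3N, THF, rt; then 30, DMAP, PhMe, rt
Reagents that add atoms: none
Why: Yamaguchi esterification through the mixed anhydride acylates the secondary C1 alcohol while the tertiary C7 alcohol stays free; the (E)-2-methylbut-2-enoyl group is configurationally stable under these conditions.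

## Compound list

1 | phloroglucinol | Oc1cc(O)cc(O)c1 | starting material
2 | 5-hydroxycyclohexane-1,3-dione | O=C1CC(O)CC(=O)C1 | intermediate
3 | rac-3-ethoxy-5-hydroxycyclohex-2-en-1-one | CCOC1=CC(=O)CC(O)C1 | intermediate
4 | (R)-3-ethoxy-5-hydroxycyclohex-2-en-1-one | O=C1C=C(OCC)C[C@@H](O)C1 | intermediate
5 | (R)-5-(tert-butyldimethylsilyloxy)-3-ethoxycyclohex-2-en-1-one | O=C1C=C(OCC)C[C@@H](O[Si](C)(C)C(C)(C)C)C1 | intermediate
6 | (R)-5-(tert-butyldimethylsilyloxy)-3-ethoxy-2-iodocyclohex-2-en-1-one | O=C1C(I)=C(OCC)C[C@@H](O[Si](C)(C)C(C)(C)C)C1 | intermediate
7 | (R)-4-(tert-butyldimethylsilyloxy)-2-ethoxy-6-oxocyclohex-1-ene-1-carbaldehyde | O=C1C(C=O)=C(OCC)C[C@@H](O[Si](C)(C)C(C)(C)C)C1 | intermediate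
8 | 3-chloro-2-(chloromethyl)prop-1-ene | C=C(CCl)CCl | starting material
9 | tributyl[2-(chloromethyl)prop-2-en-1-yl]stannane | C=C(CCl)C[Sn](CCCC)(CCCC)CCCC | intermediate
10 | (R)-5-(tert-butyldimethylsilyloxy)-2-[(1R)-3-(chloromethyl)-1-hydroxybut-3-en-1-yl]-3-ethoxycyclohex-2-en-1-one | O=C1C([C@H](O)CC(=C)CCl)=C(OCC)C[C@@H](O[Si](C)(C)C(C)(C)C)C1 | intermediate
11 | ring-closed tertiary carbinol (C9–OH, C3 enol ether, 7-methylidene; C1 and C5 as in 10; C9 not defined) | CCOC1=C2[C@H](O)CC(=C)CC2(O)C[C@H](O[Si](C)(C)C(C)(C)C)C1 | intermediate (not isolated)
12 | (1S,5R)-1-(tert-butyldimethylsilyloxy)-5-hydroxy-7-methylidenebicyclo[4.4.0]dec-4(9)-en-3-one (target locants) | O=C1C[C@@H](O[Si](C)(C)C(C)(C)C)CC2=C1[C@H](O)CC(=C)C2 | intermediate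
13 | (1S,5R)-5-(tert-butoxycarbonyloxy) derivative of 12 | O=C1C[C@@H](O[Si](C)(C)C(C)(C)C)CC2=C1[C@H](OC(=O)OC(C)(C)C)CC(=C)C2 | intermediate
14 | (1S,5R,7R)-7-(iodomethyl)-5,7-(carbonyldioxy) ring-fusion enone | O=C1C[C@@H](O[Si](C)(C)C(C)(C)C)CC2=C1[C@H]3C[C@@](CI)(C2)OC(=O)O3 | intermediate
15 | (1S,5R,7R)-1-(tert-butyldimethylsilyloxy)-7-methyl-5,7-(carbonyldioxy)bicyclo[4.4.0]dec-4(9)-en-3-one (target locants) | O=C1C[C@@H](O[Si](C)(C)C(C)(C)C)CC2=C1[C@H]3C[C@@](C)(C2)OC(=O)O3 | intermediate
16 | (1S,5R,7S)-4,9-epoxy derivative of 15, epoxide anti to the carbonate bridge | O=C1C[C@@H](O[Si](C)(C)C(C)(C)C)C[C@]23O[C@]12[C@H]4C[C@@](C)(C3)OC(=O)O4 | intermediate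
17 | p-toluenesulfonyl hydrazide | Cc1ccc(cc1)S(=O)(=O)NN | starting material
18 | C3 tosylhydrazone of 16 | Cc1ccc(cc1)S(=O)(=O)NN=C1C[C@@H](O[Si](C)(C)C(C)(C)C)C[C@]23O[C@]12[C@H]4C[C@@](C)(C3)OC(=O)O4 | intermediate (not isolated)
19 | (1R,5R,7S)-1-(tert-butyldimethylsilyloxy)-7-methyl-5,7-(carbonyldioxy)cyclodec-3-yn-9-one (target locants) | CC(C)(C)[Si](C)(C)O[C@@H]1CC#C[C@H]2C[C@@](C)(CC(=O)C1)OC(=O)O2 | intermediate
20 | C9 tert-butyldimethylsilyl enol ether (C9=C10) of 19 | CC(C)(C)[Si](C)(C)O[C@@H]1CC#C[C@H]2C[C@@](C)(CC(O[Si](C)(C)C(C)(C)C)=C1)OC(=O)O2 | intermediate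
21 | (1R,5R,7S)-alkyne-5,7-diol with C9 enol silane (present as its magnesium alkoxide) | CC(C)(C)[Si](C)(C)O[C@@H]1CC#C[C@H](O)C[C@](C)(O)CC(O[Si](C)(C)C(C)(C)C)=C1 | intermediate (not isolated)
22 | (1R,3Z,5R,7S)-3,7-dimethyl-5,7-diol with C1 silyl ether and C9 enol silane | CC(C)(C)[Si](C)(C)O[C@@H]1C/C(C)=C\[C@H](O)C[C@](C)(O)CC(O[Si](C)(C)C(C)(C)C)=C1 | intermediate
23 | C5/C7 di-tert-butylsilylene derivative of 22 | CC(C)(C)[Si](C)(C)O[C@@H]1C/C(C)=C\[C@H]2C[C@@](C)(CC(O[Si](C)(C)C(C)(C)C)=C1)O[Si](C(C)(C)C)(C(C)(C)C)O2 | intermediate
24 | ethyl bromopyruvate | CCOC(=O)C(=O)CBr | starting material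
25 | ethyl 3-acetoxy-2-oxopropanoate | CCOC(=O)C(=O)COC(C)=O | intermediate
26 | aldol adduct: C9 ketone, C10 bearing C11(OH)(CH2OAc)(CO2Et); C10 and C11 not defined | CC(C)(C)[Si](C)(C)O[C@@H]1C/C(C)=C\[C@H]2C[C@@](C)(CC(=O)C1C(O)(COC(C)=O)C(=O)OCC)O[Si](C(C)(C)C)(C(C)(C)C)O2 | intermediate
27 | (1R,3Z,5R,7S,8E)-dienol lactone with C1 silyl ether, C5/C7 silylene and C13 acetate | CC(C)(C)[Si](C)(C)O[C@@H]1C/C(C)=C\[C@H]2C[C@@](C)(/C=C3/OC(=O)C(COC(C)=O)=C31)O[Si](C(C)(C)C)(C(C)(C)C)O2 | intermediate
28 | C5,C7-diol of the dienol lactone with C1 silyl ether | CC(C)(C)[Si](C)(C)O[C@@H]1C/C(C)=C\[C@H](O)C[C@](C)(O)/C=C2/OC(=O)C(COC(C)=O)=C21 | intermediate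
29 | C5 acetate of 28 | CC(C)(C)[Si](C)(C)O[C@@H]1C/C(C)=C\[C@H](OC(C)=O)C[C@](C)(O)/C=C2/OC(=O)C(COC(C)=O)=C21 | intermediate
30 | C1 alcohol (de-tigloyl target) | O[C@@H]1C/C(C)=C\[C@H](OC(C)=O)C[C@](C)(O)/C=C2/OC(=O)C(COC(C)=O)=C21 | intermediate
31 | tiglic acid | C/C=C(\C)C(=O)O | starting material
32 | CNP0166369.1 | C/C=C(\C)C(=O)O[C@@H]1C/C(C)=C\[C@H](OC(C)=O)C[C@](C)(O)/C=C2/OC(=O)C(COC(C)=O)=C21 | target

## Step count and risks

Total step count: 24 (22 on the main line and two one-step reagent preparations, steps 7 and 18). Longest linear sequence: 22 steps (steps 1–6, 8–17 and 19–24) from phloroglucinol.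

Steps least certain to work:

**Step 14 (key).** β-Elimination of the C1 silyloxy group from the C3 ketone or its hydrazone, followed by aromatisation of ring A, may outrun the fragmentation. The carbonate bridge may also stiffen ring B and slow the bond cleavage. Fallback: from 16, condensation with 1-amino-2-phenylaziridine under neutral conditions gives the N-aziridinylimine F1. Gentle warming in toluene then triggers the same fragmentation with loss of styrene and nitrogen, without acid, and the route is rejoined at 19.

**Step 8.** The β-keto aldehyde can bind titanium through two oxygens and the push–pull aldehyde is deactivated, so facial selectivity may be poor and the addition slow. Fallback: from 7 and 8, an indium-mediated Barbier reaction with the dichloride itself, run on into the ring closure and acid treatment of step 9, gives 12 together with the C5 epimer of 12 F2. The two rigid bicyclic alcohols are separated. F2 is inverted by a Mitsunobu reaction (4-nitrobenzoic acid, PPh3, DIAD) to the (5R)-4-nitrobenzoate F3, and mild methanolysis returns to the route at 12.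

**Step 9.** Protonation or dimerisation of the allylindium species may outpace its addition to the weakly electrophilic vinylogous ester carbonyl. During the acid treatment, loss of water from C5 and migration of the exocyclic alkene would aromatise ring B. Fallback: from 10, silylation (TESCl, imidazole) gives the triethylsilyl ether F4. A magnesium Barbier reaction (Mg, THF, 0 °C, dilute) generates the allylic Grignard reagent, which adds to C9 with the classical Stork–Danheiser reactivity to give the tertiary carbinol F5. Cold 1 M HCl effects the transposition and removes the triethylsilyl group, rejoining at 12.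

**Step 15.** Enolisation may occur toward C8, or the silyl triflate may ionise the propargylic carbonate. Fallback: the enol silane mixture is carried through steps 16 and 17, since either regioisomer masks C9. Brief treatment of 23 with dilute HCl in THF gives the C9 ketone F6. LDA at −78 °C then removes a proton from the less hindered C10 methylene, and the lithium enolate is added to 25 in a lithium aldol reaction, rejoining at 26.

**Step 16.** If carbonate cleavage is incomplete when the iron catalyst is added, propargylic substitution toward an allene can compete. The carbometalation of the hindered ring alkyne may also stop short. Fallback: from 20, MeMgBr alone followed by work-up gives 21 as an isolated diol. MnO2 oxidises the propargylic C5 alcohol to the ynone F7. Me2CuLi at −78 °C adds in conjugate syn fashion to give the ring-cis β-methyl enone F8. CBS reduction with the (S)-oxazaborolidine and catecholborane restores the (5R)-carbinol under reagent control, rejoining at 22.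

**Step 20.** Hot acid may remove silyl groups or ionise the allylic C5 and C7 positions before lactonisation is complete, and the alkylidene isomers may not funnel fully into the lactone. Fallback: from 23, the Mukaiyama aldol is run with tert-butyl 3-acetoxy-2-oxopropanoate F9, made as in step 18 from the tert-butyl bromo ester, to give the tert-butyl ester adduct F10. TMSOTf and 2,6-lutidine, then aqueous work-up, cleave the tert-butyl ester without protic acid to the keto acid F11. Ac2O, Et3N and DMAP at room temperature close the enol lactone through the mixed anhydride and eliminate the acetylated tertiary alcohol, rejoining at 27.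

## Further compounds

F1 | step 14 | N-(2-phenylaziridin-1-yl)imine of 16 | c1ccccc1C1CN1N=C2C[C@@H](O[Si](C)(C)C(C)(C)C)C[C@]34O[C@]23[C@H]5C[C@@](C)(C4)OC(=O)O5
F2 | step 8 | (1S,5S)-C5 epimer of 12 | O=C1C[C@@H](O[Si](C)(C)C(C)(C)C)CC2=C1[C@@H](O)CC(=C)C2
F3 | step 8 | (1S,5R)-5-(4-nitrobenzoyloxy) derivative of 12 | O=C1C[C@@H](O[Si](C)(C)C(C)(C)C)CC2=C1[C@H](OC(=O)c3ccc(cc3)[N+](=O)[O-])CC(=C)C2
F4 | step 9 | triethylsilyl ether of 10 | O=C1C([C@H](O[Si](CC)(CC)CC)CC(=C)CCl)=C(OCC)C[C@@H](O[Si](C)(C)C(C)(C)C)C1
F5 | step 9 | triethylsilyl ether of carbinol 11 | CCOC1=C2[C@H](O[Si](CC)(CC)CC)CC(=C)CC2(O)C[C@H](O[Si](C)(C)C(C)(C)C)C1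
F6 | step 15 | C9 ketone corresponding to 23 | CC(C)(C)[Si](C)(C)O[C@@H]1C/C(C)=C\[C@H]2C[C@@](C)(CC(=O)C1)O[Si](C(C)(C)C)(C(C)(C)C)O2
F7 | step 16 | C5 ynone from 21 | CC(C)(C)[Si](C)(C)O[C@@H]1CC#CC(=O)C[C@](C)(O)CC(O[Si](C)(C)C(C)(C)C)=C1
F8 | step 16 | (3Z)-3-methyl C5 enone | CC(C)(C)[Si](C)(C)O[C@@H]1C/C(C)=C\C(=O)C[C@](C)(O)CC(O[Si](C)(C)C(C)(C)C)=C1
F9 | step 20 | tert-butyl 3-acetoxy-2-oxopropanoate | CC(=O)OCC(=O)C(=O)OC(C)(C)C
F10 | step 20 | tert-butyl ester analogue of 26 | CC(C)(C)[Si](C)(C)O[C@@H]1C/C(C)=C\[C@H]2C[C@@](C)(CC(=O)C1C(O)(COC(C)=O)C(=O)OC(C)(C)C)O[Si](C(C)(C)C)(C(C)(C)C)O2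
F11 | step 20 | keto acid corresponding to 26 | CC(C)(C)[Si](C)(C)O[C@@H]1C/C(C)=C\[C@H]2C[C@@](C)(CC(=O)C1C(O)(COC(C)=O)C(=O)O)O[Si](C(C)(C)C)(C(C)(C)C)O2
A1 | alternative 1 | ten-membered ring fused to a γ-H butenolide (C7 triethylsilyl ether, C13 silyl ether, C9 not defined) | C/C=C(\C)C(=O)O[C@@H]1C/C(C)=C\[C@H](OC(C)=O)C[C@](C)(O[Si](CC)(CC)CC)CC2OC(=O)C(CO[Si](C)(C)C(C)(C)C)=C21
A2 | alternative 2 | furan-fused ten-membered ring with free C5 carbinol | C/C=C(\C)C(=O)O[C@@H]1C/C(C)=C\[C@H](O)C[C@](C)(O[Si](CC)(CC)CC)Cc2occ(COC(C)=O)c21
A3 | alternative 3 | furan-fused ten-membered ring with C5 dithiane and free C7 carbinol | CC(C)(C)[Si](C)(C)OCc1coc2c1[C@H](O[Si](C)(C)C(C)(C)C)C/C(C)=C\C1(SCCCS1)C[C@](C)(O)C2
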